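Quinone ring numbering: C1 (C=O between the two C–OMe carbons), C2 (OMe), C3 (side chain), C4 (C=O), C5 (H), C6 (OMe). Retrosynthetic cuts: first the aryl ketone oxygen (back to a benzylic CH2), then C1–C2 and C3–C4 together, last the C(sp)–C(sp3) bond of the resulting alkyne.
Enabling feature: C1 and C4 are two acyl carbons held 1,4 across C5=C6(OMe), a maleoyl unit. C2=C3 carries exactly the substituents of an alkyne, MeO–C≡C–CH2R, so both bonds are acyl–alkyne carbon bonds that one metal atom bound to both acyl carbons can form in a single insertion/reductive elimination.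
Precursor design: the maleoyl unit is stored as the strained four-membered ring of 3-methoxycyclobutene-1,2-dione. Cobalt is inserted into its C(O)–C(O) bond (temporary five-membered metallacycle) and leaves again in the key step.
Forward order: the ynol ether chain is joined (steps 1–2). The four-membered ring is trimmed from dimethyl squarate and opened to the cobaltacycle (steps 3–5). The six-membered quinone ring, the only ring built, closes in step 6, and the benzylic CH2 is raised to the ketone in step 7. It is kept low until then so that no second Lewis-basic carbonyl meets SnCl4 or the ynol ether.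
Stereochemistry: the target has no stereocentre and no stereogenic double bond. The only selectivity to secure is the orientation of the alkyne (2,6- against 2,5-dimethoxy pattern).

Key step: step 6

Remark: in the SMILES of the cobalt compounds the donor bonds of P and N are drawn as covalent bonds with formal charges. These charges are bookkeeping only and say nothing about the oxidation state.

Step 1
Reactants: 1 3-(3,4-dimethoxyphenyl)propan-1-ol
Product: 2 4-(3-bromopropyl)-1,2-dimethoxybenzene
Conditions: CBr4, PPh3, CH2Cl2, 0 °C to rt
Reagents that add atoms: carbon tetrabromide BrC(Br)(Br)Br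
Why: Appel reaction, in which the alkoxyphosphonium salt of the primary alcohol is displaced by bromide in an SN2 process under neutral conditions that leave the electron-rich ring untouched.

Step 2
Reactants: 3 2-chloro-1,1-dimethoxyethane (chloroacetaldehyde dimethyl acetal); 2 4-(3-bromopropyl)-1,2-dimethoxybenzene
Product: 5 ynol ether 4-(5-methoxypent-4-yn-1-yl)-1,2-dimethoxybenzene, via sodium methoxyacetylide 4 (not isolated)
Conditions: NaNH2 (3.1 equiv), liq. NH3, −33 °C; then 2, THF, −33 °C to rt; water work-up, Et3N-deactivated silica
Reagents that add atoms: none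
Why: Sodium amide removes methanol and HCl from 3 by two eliminations and deprotonates the methoxyacetylene so formed, and acetylide 4 is then alkylated at carbon by the unhindered primary bromide (SN2), the classical one-flask preparation of 1-alkoxy-1-alkynes from chloroacetaldehyde acetals.

Step 3
Reactants: 6 dimethyl squarate (3,4-dimethoxycyclobut-3-ene-1,2-dione)
Product: 8 3-methoxycyclobut-3-ene-1,2-dione, via 4-hydroxy-2,3-dimethoxycyclobut-2-en-1-one 7 (not isolated)
Conditions: LiAlH(OtBu)3 (1.05 equiv), THF, −78 to −20 °C; then 2 M HCl, CH2Cl2, 0 °C to rt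
Reagents that add atoms: water O
Why: The bulky hydride adds once in 1,2-fashion to one squarate carbonyl, and acid then ionises the allylic hydroxyl of 7 to a dialkoxy-stabilised cyclobutenyl cation that takes up water at the distal C–OMe carbon and loses methanol, the standard 1,2-addition/hydrolysis route from squarates to 3-alkoxycyclobutenediones.

Step 4
Reactants: 8 3-methoxycyclobut-3-ene-1,2-dione
Product: 9 maleoylcobalt complex CoCl(PPh3)2[C(O)C(OMe)=CHC(O)], a five-membered cobaltacycle with both acyl carbons on cobalt
Conditions: CoCl(PPh3)3 (1.0 equiv), benzene, rt, Ar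
Reagents that add atoms: chlorotris(triphenylphosphine)cobalt CoCl(PPh3)3 Cl[Co-3]([P+](c1ccccc1)(c1ccccc1)c1ccccc1)([P+](c1ccccc1)(c1ccccc1)c1ccccc1)[P+](c1ccccc1)(c1ccccc1)c1ccccc1
Why: Oxidative addition of monovalent cobalt into the strained, electron-poor C(O)–C(O) bond of the cyclobutenedione (C–C activation driven by release of ring strain) gives the five-membered trivalent-cobalt metallacycle, which should precipitate from benzene and so escape the liberated phosphine.

Step 5
Reactants: 9 CoCl(PPh3)2[C(O)C(OMe)=CHC(O)]
Product: 10 CoCl(dmgH2)(py)[C(O)C(OMe)=CHC(O)] (dmgH2 = neutral chelating dimethylglyoxime, py = pyridine; octahedral)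
Conditions: dimethylglyoxime (1.1 equiv), pyridine, rt
Reagents that add atoms: dimethylglyoxime CC(=NO)C(C)=NO; pyridine c1ccncc1
Why: Ligand exchange, in which the chelating dioxime and pyridine displace both phosphines to give an air-stable octahedral complex whose single pyridine is easily removed by a Lewis acid, the known activated form of maleoylcobalt complexes for quinone synthesis.

Step 6
Reactants: 10 CoCl(dmgH2)(py)[C(O)C(OMe)=CHC(O)]; 5 ynol ether 4-(5-methoxypent-4-yn-1-yl)-1,2-dimethoxybenzene
Product: 12 2,6-dimethoxy-3-[3-(3,4-dimethoxyphenyl)propyl]-1,4-benzoquinone, via seven-membered cobaltacycle 11 (not isolated)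
Conditions: SnCl4 (2.2 equiv), 2,6-di-tert-butylpyridine, CH2Cl2, −40 °C; then 5 (1.2 equiv, slow addition), −40 °C to rt; aq. NaHCO3, air
Reagents that add atoms: none
Why: SnCl4 strips the pyridine from 10, which frees a site on trivalent cobalt cis to both acyl carbons, and binds the C4 oxygen, the more basic one because C4=O is the carbonyl of a vinylogous ester (MeO–C6=C5–C4=O); the coordinated ynol ether then inserts into the unactivated Co–C1 acyl bond (C1–C2 bond, cobaltacycle 11), and C–C reductive elimination joins C3 to C4 and expels monovalent cobalt. The closest known reaction type is the Lewis-acid-promoted synthesis of 1,4-benzoquinones from maleoylcobalt dimethylglyoxime complexes and alkynes, where a methoxy group on the maleoyl unit steers unsymmetrical alkynes through the same carbonyl complexation. The six-membered ring is closed as a formal [4+2] union, by enlargement of the five-membered metallacycle to the seven-membered one (migratory insertion) followed by ring contraction with loss of the metal (reductive elimination); no stereocentre is formed. The step needs orientational selectivity, and two matched biases of the substrates secure it: the tin-bound C4 acyl is carbene-like, holds on to cobalt and migrates last, and the oxygen-polarised alkyne receives the migrating C1 acyl at its electrophilic and less hindered C–OMe terminus while cobalt keeps the nucleophilic, alkyl-bearing terminus, as in the carbometalation of ynol ethers. An outer-sphere attack of the nucleophilic alkyne carbon on the tin-activated C4 would lead to the same 2,6-dimethoxy pattern, so both conceivable pathways converge. Chemoselectivity rests on the methylene-level side chain, which offers no competing carbonyl, and on slow addition of 5 to the precomplexed 10 beside a hindered base that removes adventitious HCl before it can add to the ynol ether.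

Step 7
Reactants: 12 2,6-dimethoxy-3-[3-(3,4-dimethoxyphenyl)propyl]-1,4-benzoquinone
Product: 13 evelynin, 2,6-dimethoxy-3-[3-(3,4-dimethoxyphenyl)-3-oxopropyl]-1,4-benzoquinone
Conditions: DDQ (2.5 equiv), aqueous AcOH, rt
Reagents that add atoms: water O
Why: DDQ abstracts hydride from the benzylic CH2 para to a methoxy group, water traps the cation and the electron-rich benzylic alcohol is oxidised on by a second equivalent (DDQ benzylic oxygenation of alkyl-methoxyarenes), while the electron-poor quinone and its neighbouring CH2 are inert to hydride abstraction.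

Compound list
1 | 3-(3,4-dimethoxyphenyl)propan-1-ol | COc1ccc(CCCO)cc1OC | starting material
2 | 4-(3-bromopropyl)-1,2-dimethoxybenzene | COc1ccc(CCCBr)cc1OC | intermediate
3 | 2-chloro-1,1-dimethoxyethane | COC(CCl)OC | starting material
4 | sodium methoxyacetylide | COC#[C-].[Na+] | intermediate
5 | 4-(5-methoxypent-4-yn-1-yl)-1,2-dimethoxybenzene | COC#CCCCc1ccc(OC)c(OC)c1 | intermediate
6 | dimethyl squarate | COC1=C(OC)C(=O)C1=O | starting material
7 | 4-hydroxy-2,3-dimethoxycyclobut-2-en-1-one (racemic) | COC1=C(OC)C(O)C1=O | intermediate
8 | 3-methoxycyclobut-3-ene-1,2-dione | COC1=CC(=O)C1=O | intermediate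
9 | CoCl(PPh3)2[C(O)C(OMe)=CHC(O)] | COC1=CC(=O)[Co-2](Cl)([P+](c2ccccc2)(c2ccccc2)c2ccccc2)([P+](c2ccccc2)(c2ccccc2)c2ccccc2)C1=O | intermediate
10 | CoCl(dmgH2)(py)[C(O)C(OMe)=CHC(O)] | COC1=CC(=O)[Co-3]2(Cl)([n+]3ccccc3)([N+](O)=C(C)C(C)=[N+]2O)C1=O | intermediate
11 | seven-membered cobaltacycle CoCl(dmgH2)[C(O)CH=C(OMe)C(O)C(OMe)=C(CH2CH2CH2Ar)], drawn without the tin Lewis acid on the C4 oxygen | COC1=CC(=O)[Co-2]2(Cl)([N+](O)=C(C)C(C)=[N+]2O)C(CCCc2ccc(OC)c(OC)c2)=C(OC)C1=O | intermediate
12 | 2,6-dimethoxy-3-[3-(3,4-dimethoxyphenyl)propyl]-1,4-benzoquinone | COC1=CC(=O)C(CCCc2ccc(OC)c(OC)c2)=C(OC)C1=O | intermediate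
13 | evelynin | COC1=CC(=O)C(CCC(=O)c2ccc(OC)c(OC)c2)=C(OC)C1=O | target

Total step count: 7. Longest linear sequence: 5 (steps 3, 4, 5, 6, 7).

Steps most likely to fail

(a) Step 6. Orientational control of the insertion may be lost. The ynol ether may also be consumed by acid-induced hydration, hydrochlorination or oligomerisation before it reaches cobalt.
- The fallback makes the same two bonds one after the other, without metal acyl or Lewis acid, by the cyclobutenone ring expansion (Moore rearrangement, alkenyl variant). It sets out from 5 and 8 and returns at 12.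
- Syn hydrostannation of 5 (Bu3SnH, cat. Pd(PPh3)4, THF) should give (E)-tributyl[5-(3,4-dimethoxyphenyl)-1-methoxypent-1-en-1-yl]stannane F1.
- Tin–lithium exchange (n-BuLi, THF, −78 °C) should give (Z)-[5-(3,4-dimethoxyphenyl)-1-methoxypent-1-en-1-yl]lithium F2.
- F2 should add to the more electrophilic carbonyl of 8, the one next to C–OMe and not part of the vinylogous ester. This should give 4-[(Z)-5-(3,4-dimethoxyphenyl)-1-methoxypent-1-en-1-yl]-4-hydroxy-3-methoxycyclobut-2-en-1-one F3.
- Heating in toluene at reflux (4π ring opening, 6π closure, tautomerisation) should give 2,6-dimethoxy-3-[3-(3,4-dimethoxyphenyl)propyl]benzene-1,4-diol F4. Here the site of the carbonyl addition fixes the substitution pattern.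
- Oxidation with Ag2O in Et2O should give 12.

(b) Step 7. The benzylic cation may lose a proton to give a styrene that is oxidised further. It may be captured by the C4 carbonyl oxygen, or oxygenation may stop halfway.
- The fallback brings the ketone in before the ring-forming event, so that the cobalt step ends the synthesis. It sets out from 3 (through acetylide 4) and returns at 13.
- Acetylide 4 should open oxirane in liq. NH3/THF to give 4-methoxybut-3-yn-1-ol F5.
- MsCl/Et3N should give 4-methoxybut-3-yn-1-yl methanesulfonate F6, and a Finkelstein reaction (NaI, NaHCO3, acetone) should give 4-iodo-1-methoxybut-1-yne F7.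
- Iodine–lithium exchange (t-BuLi, 2 equiv, Et2O/pentane, −78 °C) should give (4-methoxybut-3-yn-1-yl)lithium F8.
- Weinreb ketone synthesis of F8 with commercial N-methoxy-N-methyl-3,4-dimethoxybenzamide (CON(C)C(=O)c1ccc(OC)c(OC)c1), quenched with pH 7 buffer, should give 1-(3,4-dimethoxyphenyl)-5-methoxypent-4-yn-1-one F9.
- F9 takes the place of 5 under the conditions of step 6, with one further equivalent of SnCl4 to saturate the aryl ketone. Its union with 10 should give 13 directly.

(c) Step 2. Amide-induced E2 elimination of the bromide, poor solubility of 2 in ammonia, and decay of the acetylide on warming may all outrun the alkylation.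
- The fallback makes the triple bond from an ester by elimination instead of by alkylating an acetylide. It sets out from 2 and returns at 5.
- Malonic ester alkylation (dimethyl malonate, NaH, DMF) should give dimethyl 2-[3-(3,4-dimethoxyphenyl)propyl]malonate F10.
- Krapcho dealkoxycarbonylation (LiCl, wet DMSO, 150 °C) should give methyl 5-(3,4-dimethoxyphenyl)pentanoate F11.
- LDA followed by ClP(O)(OEt)2 (THF, −78 °C) should give the ketene acetal phosphate diethyl [5-(3,4-dimethoxyphenyl)-1-methoxypent-1-en-1-yl] phosphate F12 (either alkene geometry serves).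
- t-BuLi (2 equiv, THF, −100 to −78 °C) should eliminate diethyl phosphate to give 5.

Further compounds
F1 | step 6 | (E)-tributyl[5-(3,4-dimethoxyphenyl)-1-methoxypent-1-en-1-yl]stannane | CO/C(=C\CCCc1ccc(OC)c(OC)c1)[Sn](CCCC)(CCCC)CCCC
F2 | step 6 | (Z)-[5-(3,4-dimethoxyphenyl)-1-methoxypent-1-en-1-yl]lithium | CO/C([Li])=C\CCCc1ccc(OC)c(OC)c1
F3 | step 6 | 4-[(Z)-5-(3,4-dimethoxyphenyl)-1-methoxypent-1-en-1-yl]-4-hydroxy-3-methoxycyclobut-2-en-1-one (racemic) | CO/C(=C\CCCc1ccc(OC)c(OC)c1)C1(O)C(OC)=CC1=O
F4 | step 6 | 2,6-dimethoxy-3-[3-(3,4-dimethoxyphenyl)propyl]benzene-1,4-diol | COc1cc(O)c(CCCc2ccc(OC)c(OC)c2)c(OC)c1O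
F5 | step 7 | 4-methoxybut-3-yn-1-ol | COC#CCCO
F6 | step 7 | 4-methoxybut-3-yn-1-yl methanesulfonate | COC#CCCOS(C)(=O)=O
F7 | step 7 | 4-iodo-1-methoxybut-1-yne | COC#CCCI
F8 | step 7 | (4-methoxybut-3-yn-1-yl)lithium | [Li]CCC#COC
F9 | step 7 | 1-(3,4-dimethoxyphenyl)-5-methoxypent-4-yn-1-one | COC#CCCC(=O)c1ccc(OC)c(OC)c1
F10 | step 2 | dimethyl 2-[3-(3,4-dimethoxyphenyl)propyl]malonate | COC(=O)C(CCCc1ccc(OC)c(OC)c1)C(=O)OC
F11 | step 2 | methyl 5-(3,4-dimethoxyphenyl)pentanoate | COC(=O)CCCCc1ccc(OC)c(OC)c1
F12 | step 2 | diethyl [5-(3,4-dimethoxyphenyl)-1-methoxypent-1-en-1-yl] phosphate | CCOP(=O)(OCC)OC(OC)=CCCCc1ccc(OC)c(OC)c1
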